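**Retrosynthetic overview**

1. The target is an all-trans (2R,3S,4S) 4-arylflavan-3-ol (rings A, C, B) whose C4 carries ring E of a flavonol (rings D, F, E). The last steps are hydrogenolysis of seven benzyl ethers and, before that, conversion of a C3–B bond into the C3–OH with retention.
2. Key disconnection: ring C is closed by a cationic [4+2] annulation of oxa-Povarov type that forms C2–C3 and C4–C4a at once. The partners are an O-aryl oxocarbenium ion (C4a=C8a–O1=C2, from a diaryl acetal of 3,4-bis(benzyloxy)benzaldehyde) and an (E)-alkenyl boronate (C3=C4) that already carries the benzylated flavonol.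
3. Enabling feature: C4 is benzylic to ring E carbon C2', which has oxygen at C3' (ortho) and C5' (para), so a C4 cation is stabilised, and C4a of ring A is ortho to O1, so it can close ring C. The boron on C3, in a pinene-derived PIDA cage (the only bought chirality), is β-cation stabiliser, face director and masked hydroxyl in one.
4. The alkenyl boronate comes from a Heck coupling of a 2'-bromoflavonol with vinyl PIDA boronate; flavonol ring F comes from a Claisen–Schmidt condensation and an Algar–Flynn–Oyamada cyclisation.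
5. Ring order: rings A, B, D and E are bought; ring F is formed in step 6 and ring C in step 11.

Key step: step 11

Assumption: PIDA boronates are written without the N→B dative bond, and the isopinocampheyl ligand is taken to block one alkene face; the enantiomer that leads to the (3S) boronate is meant (both enantiomers of the amine are commercial).

**Route**

Step 1
Reactants: 1 isopinocampheylamine
Product: 2 dibenzyl N-isopinocampheyliminodiacetate
Conditions: BrCH2CO2Bn (2.2 equiv), iPr2NEt, MeCN, 60 °C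
Reagents that add atoms: benzyl bromoacetate, O=C(CBr)OCc1ccccc1
Why: Double SN2 N-alkylation of the hindered primary amine with an activated α-bromo ester should stop at the tertiary amine, and the four bought pinane stereocentres are not touched.

Step 2
Reactants: 2 dibenzyl N-isopinocampheyliminodiacetate
Product: 3 N-isopinocampheyliminodiacetic acid (PIDA)
Conditions: H2 (1 atm), Pd/C, MeOH, rt
Reagents that add atoms: none
Why: Hydrogenolysis of the two benzyl esters should free the diacid under neutral conditions.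

Step 3
Reactants: 3 PIDA; 4 2,4,6-trivinylboroxin–pyridine complex
Product: 5 vinyl PIDA boronate
Conditions: toluene/DMSO (10:1), BHT (cat.), Dean–Stark, reflux
Reagents that add atoms: none
Why: Dehydrative condensation of a boronic anhydride with an N-substituted iminodiacetic acid, driven by azeotropic removal of water, should give the bench-stable tetracoordinate boronate.

Step 4
Reactants: 6 3,4,5-tris(benzyloxy)benzaldehyde
Product: 7 2-bromo-3,4,5-tris(benzyloxy)benzaldehyde
Conditions: NBS, MeCN, 50 °C, dark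
Reagents that add atoms: N-bromosuccinimide, O=C1CCC(=O)N1Br
Why: Electrophilic aromatic bromination can only occur at the two equivalent free ring positions, each ortho and para to a benzyloxy group.

Step 5
Reactants: 7 2-bromo-3,4,5-tris(benzyloxy)benzaldehyde; 8 1-[4-(benzyloxy)-2-hydroxyphenyl]ethan-1-one
Product: 9 (E)-3-[2-bromo-3,4,5-tris(benzyloxy)phenyl]-1-[4-(benzyloxy)-2-hydroxyphenyl]prop-2-en-1-one
Conditions: KOH, EtOH/THF, rt
Reagents that add atoms: none
Why: Claisen–Schmidt aldol condensation with E1cB dehydration should give the (E)-chalcone.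

Step 6
Reactants: 9 (E)-2'-hydroxychalcone
Product: 11 7-(benzyloxy)-2-[2-bromo-3,4,5-tris(benzyloxy)phenyl]-3-hydroxy-4H-chromen-4-one, via trans-dihydroflavonol 10 (not isolated)
Conditions: 30% H2O2, aq NaOH, MeOH/THF, 0 °C → rt
Reagents that add atoms: hydrogen peroxide, OO
Why: The Algar–Flynn–Oyamada oxidative cyclisation of a 2'-hydroxychalcone should close ring F as the flavonol, and the absence of a 6'-substituent on the acetophenone ring disfavours the aurone pathway.

Step 7
Reactants: 11 3-hydroxyflavone bromide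
Product: 12 3,7-bis(benzyloxy)-2-[2-bromo-3,4,5-tris(benzyloxy)phenyl]-4H-chromen-4-one
Conditions: BnBr, K2CO3, DMF, 60 °C
Reagents that add atoms: benzyl bromide, BrCc1ccccc1
Why: Williamson etherification of the acidic 3-hydroxyl removes the last free OH before the palladium and acid steps.

Step 8
Reactants: 12 pentabenzyl 2'-bromoflavonol; 5 vinyl PIDA boronate
Product: 13 3,7-bis(benzyloxy)-2-{3,4,5-tris(benzyloxy)-2-[(E)-2-(PIDA-boryl)ethenyl]phenyl}-4H-chromen-4-one
Conditions: Pd2(dba)3, P(t-Bu)3·HBF4, Cy2NMe, 1,4-dioxane, 90 °C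
Reagents that add atoms: none
Why: In this Heck reaction, oxidative addition of zerovalent palladium (bulky, electron-rich phosphine for the doubly ortho-substituted bromide), insertion with the aryl group going to the unsubstituted alkene carbon and syn β-hydride elimination should give the (E)-alkenyl boronate, and the tetracoordinate boron cannot transmetalate, so no Suzuki-type coupling competes.

Step 9
Reactants: 14 3,4-bis(benzyloxy)benzaldehyde
Product: 15 1,2-bis(benzyloxy)-4-(dichloromethyl)benzene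
Conditions: (COCl)2, Ph3PO (15 mol %), CHCl3, rt; evaporate, use crude
Reagents that add atoms: oxalyl chloride, O=C(Cl)C(=O)Cl
Why: Deoxydichlorination of the aldehyde by the chlorophosphonium salt formed in situ from Ph3PO and oxalyl chloride should give the geminal dichloride without touching the benzyl ethers.

Step 10
Reactants: 15 geminal dichloride; 16 3-hydroxyphenyl benzoate (2.1 equiv)
Product: 17 [3,4-bis(benzyloxy)phenyl]methylenebis(oxy-3,1-phenylene) dibenzoate (diaryl acetal)
Conditions: 2,6-lutidine, CH2Cl2, 0 °C → rt; Et3N-treated silica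
Reagents that add atoms: none
Why: Two SN1-type substitutions of the p-alkoxy-stabilised benzylic chlorides by the phenol (Williamson-type acetal formation) should give the symmetric acetal, and the weak, hindered base removes HCl without forming free phenoxide, so benzoyl transfer is avoided.

Step 11
Reactants: 13 (E)-alkenyl PIDA boronate (ligand enantiomer chosen for the drawn configuration of 20); 17 diaryl acetal (1.3 equiv)
Product: 20 (2S,3S,4S)-2-[3,4-bis(benzyloxy)phenyl]-4-{2,3,4-tris(benzyloxy)-6-[3,7-bis(benzyloxy)-4-oxo-4H-chromen-2-yl]phenyl}-3-(PIDA-boryl)-3,4-dihydro-2H-chromen-7-yl benzoate, via oxocarbenium triflimide 18 (not isolated), via benzylic cation 19 (not isolated)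
Conditions: Tf2NH (10 mol %), 4 Å MS, CH2Cl2, −78 → −30 °C; Et3N quench
Reagents that add atoms: none
Why: Proposed new method: Tf2NH ionises the diaryl acetal 17 (either aryloxide leaving gives the same ion) to the (E)-O-aryl oxocarbenium ion 18, a cationic 2-oxadiene (C4a=C8a–O1=C2) whose C2 is attacked by the boron-bearing carbon of alkene 13 to give the benzylic cation 19, stabilised by the ortho and para benzyloxy groups of ring E and by the β C–B bond, and the proton lost on ring closure turns the acid over. The closest known reaction types are the Lewis acid-promoted oxa-Povarov reaction of O-aryl oxocarbenium ions with styrenes and Povarov reactions of (E)-anethole, which give all-trans 2,3,4-trisubstituted products; new here are the alkenyl boronate as the 2π partner and its chiral boron ligand as the source of absolute control, for which the face-selective epoxidation of alkenyl PIDA boronates is the precedent. Ring C closes by a 6-endo-trig Friedel–Crafts attack on C4 of the ring A carbon that is ortho to O1 and para to the benzoyloxy group. C3 is set by the isopinocampheyl group of the PIDA cage, which shields one face of the alkene; C4 follows from the (E) geometry because both bonds form on the same face (3,4-trans); C2 follows from an approach with ring E endo and the boron cage exo to the oxadiene (2,3-trans), so all three groups end up equatorial. The step needs regioselectivity (attack at the boron-bearing carbon, which the aryl group and the β-boron effect both favour, and closure para rather than ortho to the benzoate, the ortho site being flanked by two oxygens) and chemoselectivity over loss of boron and over intermolecular Friedel–Crafts alkylation. The tetracoordinate boron, which no nucleophile can attack, and the benzoate, which tempers ring A until the cation is held next to it, are there to secure these.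

Step 12
Reactants: 20 chroman PIDA boronate
Product: 22 3,7-bis(benzyloxy)-2-{3,4,5-tris(benzyloxy)-2-[(2R,3S,4S)-2-[3,4-bis(benzyloxy)phenyl]-3,7-dihydroxy-3,4-dihydro-2H-chromen-4-yl]phenyl}-4H-chromen-4-one, via boronic acid 21 (not isolated)
Conditions: 30% H2O2, 1 M aq NaOH, THF, 0 °C → rt; aq NH4Cl
Reagents that add atoms: hydrogen peroxide, OO
Why: In this boronate oxidation, hydroxide opens the PIDA cage and cleaves the aryl benzoate, hydroperoxide adds to boron and C3 migrates from boron to oxygen with retention, so the C–B bond becomes the 3S hydroxyl without touching C2 or C4, and peroxide is present from the start so that migration outruns β-elimination of the ring A aryloxide.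

Step 13
Reactants: 22 heptabenzyl ether
Product: 23 3,7-dihydroxy-2-{3,4,5-trihydroxy-2-[(2R,3S,4S)-2-(3,4-dihydroxyphenyl)-3,7-dihydroxy-3,4-dihydro-2H-chromen-4-yl]phenyl}-4H-chromen-4-one (target)
Conditions: H2 (1 atm), Pd(OH)2/C, THF/MeOH (1:1), rt; filtration under N2, Sephadex LH-20
Reagents that add atoms: none
Why: Hydrogenolysis over palladium should cleave only the seven O–benzyl bonds, since the flavonol double bond and the flavan C2–O1 and C4–aryl bonds are expected to survive these neutral conditions, and no stereocentre is involved.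

**Compound list**

1 | 2,6,6-trimethylbicyclo[3.1.1]heptan-3-amine (isopinocampheylamine, one enantiomer; the SMILES omit the stereocentres of the isopinocampheyl group throughout) | NC1CC2CC(C1C)C2(C)C | starting material
2 | dibenzyl 2,2'-[(2,6,6-trimethylbicyclo[3.1.1]heptan-3-yl)azanediyl]diacetate | O=C(CN(CC(=O)OCc1ccccc1)C1CC2CC(C1C)C2(C)C)OCc1ccccc1 | intermediate
3 | N-isopinocampheyliminodiacetic acid (PIDA) | O=C(O)CN(CC(=O)O)C1CC2CC(C1C)C2(C)C | intermediate
4 | 2,4,6-trivinylboroxin–pyridine complex | C=CB1OB(C=C)OB(C=C)O1.c1ccncc1 | starting material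
5 | vinyl PIDA boronate, 2-ethenyl-6-(2,6,6-trimethylbicyclo[3.1.1]heptan-3-yl)-1,3,6,2-dioxazaborocane-4,8-dione (N→B bond not drawn) | C=CB1OC(=O)CN(CC(=O)O1)C1CC2CC(C1C)C2(C)C | intermediate
6 | 3,4,5-tris(benzyloxy)benzaldehyde | O=Cc1cc(OCc2ccccc2)c(OCc2ccccc2)c(OCc2ccccc2)c1 | starting material
7 | 2-bromo-3,4,5-tris(benzyloxy)benzaldehyde | O=Cc1cc(OCc2ccccc2)c(OCc2ccccc2)c(OCc2ccccc2)c1Br | intermediate
8 | 1-[4-(benzyloxy)-2-hydroxyphenyl]ethan-1-one | CC(=O)c1ccc(OCc2ccccc2)cc1O | starting material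
9 | (E)-3-[2-bromo-3,4,5-tris(benzyloxy)phenyl]-1-[4-(benzyloxy)-2-hydroxyphenyl]prop-2-en-1-one | O=C(/C=C/c1cc(OCc2ccccc2)c(OCc2ccccc2)c(OCc2ccccc2)c1Br)c1ccc(OCc2ccccc2)cc1O | intermediate
10 | (±)-trans-7-(benzyloxy)-2-[2-bromo-3,4,5-tris(benzyloxy)phenyl]-3-hydroxychroman-4-one (racemic, 2,3-trans, no descriptors in the SMILES; not isolated) | O=C1c2ccc(OCc3ccccc3)cc2OC(c2cc(OCc3ccccc3)c(OCc3ccccc3)c(OCc3ccccc3)c2Br)C1O | intermediate
11 | 7-(benzyloxy)-2-[2-bromo-3,4,5-tris(benzyloxy)phenyl]-3-hydroxy-4H-chromen-4-one | O=c1c(O)c(-c2cc(OCc3ccccc3)c(OCc3ccccc3)c(OCc3ccccc3)c2Br)oc2cc(OCc3ccccc3)ccc12 | intermediate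
12 | 3,7-bis(benzyloxy)-2-[2-bromo-3,4,5-tris(benzyloxy)phenyl]-4H-chromen-4-one | O=c1c(OCc2ccccc2)c(-c2cc(OCc3ccccc3)c(OCc3ccccc3)c(OCc3ccccc3)c2Br)oc2cc(OCc3ccccc3)ccc12 | intermediate
13 | 3,7-bis(benzyloxy)-2-{3,4,5-tris(benzyloxy)-2-[(E)-2-(PIDA-boryl)ethenyl]phenyl}-4H-chromen-4-one (PIDA-boryl = 6-isopinocampheyl-4,8-dioxo-1,3,6,2-dioxazaborocan-2-yl) | O=c1c(OCc2ccccc2)c(-c2cc(OCc3ccccc3)c(OCc3ccccc3)c(OCc3ccccc3)c2/C=C/B2OC(=O)CN(CC(=O)O2)C2CC3CC(C2C)C3(C)C)oc2cc(OCc3ccccc3)ccc12 | intermediate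
14 | 3,4-bis(benzyloxy)benzaldehyde | O=Cc1ccc(OCc2ccccc2)c(OCc2ccccc2)c1 | starting material
15 | 1,2-bis(benzyloxy)-4-(dichloromethyl)benzene | ClC(Cl)c1ccc(OCc2ccccc2)c(OCc2ccccc2)c1 | intermediate
16 | 3-hydroxyphenyl benzoate (resorcinol monobenzoate) | O=C(Oc1cccc(O)c1)c1ccccc1 | starting material
17 | [3,4-bis(benzyloxy)phenyl]methylenebis(oxy-3,1-phenylene) dibenzoate | O=C(Oc1cccc(OC(Oc2cccc(OC(=O)c3ccccc3)c2)c2ccc(OCc3ccccc3)c(OCc3ccccc3)c2)c1)c1ccccc1 | intermediate
18 | (E)-[3-(benzoyloxy)phenyl][3,4-bis(benzyloxy)benzylidene]oxonium bis(trifluoromethanesulfonyl)imide (not isolated) | O=C(Oc1cccc(/[O+]=C/c2ccc(OCc3ccccc3)c(OCc3ccccc3)c2)c1)c1ccccc1.O=S(=O)([N-]S(=O)(=O)C(F)(F)F)C(F)(F)F | intermediate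
19 | open-chain benzylic cation after C2–C3 bond formation, cation at C4 on ring E, C2 and C3 already set, triflimide salt (not isolated) | O=c1c(OCc2ccccc2)c(-c2cc(OCc3ccccc3)c(OCc3ccccc3)c(OCc3ccccc3)c2[CH+][C@H](B2OC(=O)CN(CC(=O)O2)C2CC3CC(C2C)C3(C)C)[C@H](Oc2cccc(OC(=O)c3ccccc3)c2)c2ccc(OCc3ccccc3)c(OCc3ccccc3)c2)oc2cc(OCc3ccccc3)ccc12.O=S(=O)([N-]S(=O)(=O)C(F)(F)F)C(F)(F)F | intermediate
20 | (2S,3S,4S)-2-[3,4-bis(benzyloxy)phenyl]-4-{2,3,4-tris(benzyloxy)-6-[3,7-bis(benzyloxy)-4-oxo-4H-chromen-2-yl]phenyl}-3-(PIDA-boryl)-3,4-dihydro-2H-chromen-7-yl benzoate (2,3-trans, 3,4-trans) | O=c1c(OCc2ccccc2)c(-c2cc(OCc3ccccc3)c(OCc3ccccc3)c(OCc3ccccc3)c2[C@@H]2c3ccc(OC(=O)c4ccccc4)cc3O[C@H](c3ccc(OCc4ccccc4)c(OCc4ccccc4)c3)[C@H]2B2OC(=O)CN(CC(=O)O2)C2CC3CC(C2C)C3(C)C)oc2cc(OCc3ccccc3)ccc12 | intermediate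
21 | [(2S,3S,4S)-2-[3,4-bis(benzyloxy)phenyl]-4-{2,3,4-tris(benzyloxy)-6-[3,7-bis(benzyloxy)-4-oxo-4H-chromen-2-yl]phenyl}-7-hydroxy-3,4-dihydro-2H-chromen-3-yl]boronic acid (not isolated) | O=c1c(OCc2ccccc2)c(-c2cc(OCc3ccccc3)c(OCc3ccccc3)c(OCc3ccccc3)c2[C@@H]2c3ccc(O)cc3O[C@H](c3ccc(OCc4ccccc4)c(OCc4ccccc4)c3)[C@H]2B(O)O)oc2cc(OCc3ccccc3)ccc12 | intermediate
22 | 3,7-bis(benzyloxy)-2-{3,4,5-tris(benzyloxy)-2-[(2R,3S,4S)-2-[3,4-bis(benzyloxy)phenyl]-3,7-dihydroxy-3,4-dihydro-2H-chromen-4-yl]phenyl}-4H-chromen-4-one | O=c1c(OCc2ccccc2)c(-c2cc(OCc3ccccc3)c(OCc3ccccc3)c(OCc3ccccc3)c2[C@@H]2c3ccc(O)cc3O[C@H](c3ccc(OCc4ccccc4)c(OCc4ccccc4)c3)[C@H]2O)oc2cc(OCc3ccccc3)ccc12 | intermediate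
23 | 3,7-dihydroxy-2-{3,4,5-trihydroxy-2-[(2R,3S,4S)-2-(3,4-dihydroxyphenyl)-3,7-dihydroxy-3,4-dihydro-2H-chromen-4-yl]phenyl}-4H-chromen-4-one (CNP0381334.2) | O=c1c(O)c(-c2cc(O)c(O)c(O)c2[C@@H]2c3ccc(O)cc3O[C@H](c3ccc(O)c(O)c3)[C@H]2O)oc2cc(O)ccc12 | target

**Step count and risks**

Total step count: 13. Longest linear sequence: 8 steps (steps 4, 5, 6, 7, 8, 11, 12, 13).

Steps most likely to fail:

1. Step 11 (proposed new method). The twisted, doubly ortho-substituted styrene may react too slowly, so that self-condensation of the acetal takes over. The β-boryl cation may lose its boron group (net alkenyl transfer) before ring closure, or the PIDA cage may give poor facial selectivity. The fallback uses known reactions only and forms the two bonds in separate steps; it sets out from 12, 14 and 16 and returns at 22. Copper-free Sonogashira coupling of 12 with ethynyltrimethylsilane (PdCl2(MeCN)2, XPhos, Cs2CO3, MeCN, 80 °C) would give the silyl alkyne F1, and K2CO3/MeOH the terminal alkyne F2. Catalytic asymmetric addition of F2 to aldehyde 14 (Me2Zn, ProPhenol ligand of the enantiomer that delivers the S carbinol, toluene) would give the (S)-propargylic alcohol F3. Mitsunobu etherification with phenol 16 (PPh3, DIAD, toluene, 0 °C) would invert this centre and give the (R)-aryl propargyl ether F4. Hydroarylation catalysed by Ph3PAuNTf2 (monovalent gold, 6-endo-dig, closure para to the benzoate) would close ring C as the 2H-chromene F5. Hydroboration–oxidation (BH3·SMe2, THF, 0 °C; then NaOH, H2O2) should add anti to the C2 aryl group, set C3 and C4 in one event, cleave the benzoate and rejoin the route at 22.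

2. Step 8. Oxidative addition and insertion at a bromide flanked by two ortho substituents may be slow, so that hydrodebromination or catalyst decay wins. The fallback sets out from 5 and returns at 13. Cross-metathesis of 5 with vinylboronic acid pinacol ester (second-generation Grubbs catalyst, RuCl2(H2IMes)(PCy3)(=CHPh), CH2Cl2, 40 °C) would give the (E)-bis-boryl ethene F6. A Suzuki–Miyaura coupling of its pinacol boronate end with 12 (Pd(OAc)2, SPhos, anhydrous K3PO4, THF, 45 °C) would then form the aryl–alkenyl bond by transmetalation, leave the tetracoordinate PIDA boronate untouched and give 13.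

3. Step 12. The boron ate complex may undergo β-elimination of the ring A aryloxide, which opens ring C, and alkaline peroxide may attack the pyranone ring F. The fallback sets out from 20 and returns at 22. Ligand exchange (pinacol, NaHCO3, MeOH/THF, 45 °C) would give the pinacol boronate F7. Anhydrous oxidation with trimethylamine N-oxide (THF, 60 °C) and mild hydrolysis would give the alcohol benzoate F8 with retention at C3 and without free hydroxide. K2CO3/MeOH at 0 °C would then remove the benzoate and give 22.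

**Further compounds**

F1 | step 11 | 3,7-bis(benzyloxy)-2-{3,4,5-tris(benzyloxy)-2-[(trimethylsilyl)ethynyl]phenyl}-4H-chromen-4-one | O=c1c(OCc2ccccc2)c(-c2cc(OCc3ccccc3)c(OCc3ccccc3)c(OCc3ccccc3)c2C#C[Si](C)(C)C)oc2cc(OCc3ccccc3)ccc12
F2 | step 11 | 3,7-bis(benzyloxy)-2-[3,4,5-tris(benzyloxy)-2-ethynylphenyl]-4H-chromen-4-one | O=c1c(OCc2ccccc2)c(-c2cc(OCc3ccccc3)c(OCc3ccccc3)c(OCc3ccccc3)c2C#C)oc2cc(OCc3ccccc3)ccc12
F3 | step 11 | 3,7-bis(benzyloxy)-2-{3,4,5-tris(benzyloxy)-2-[(3S)-3-[3,4-bis(benzyloxy)phenyl]-3-hydroxyprop-1-yn-1-yl]phenyl}-4H-chromen-4-one | O=c1c(OCc2ccccc2)c(-c2cc(OCc3ccccc3)c(OCc3ccccc3)c(OCc3ccccc3)c2C#C[C@@H](O)c2ccc(OCc3ccccc3)c(OCc3ccccc3)c2)oc2cc(OCc3ccccc3)ccc12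
F4 | step 11 | 3-{[(1R)-1-[3,4-bis(benzyloxy)phenyl]-3-{2,3,4-tris(benzyloxy)-6-[3,7-bis(benzyloxy)-4-oxo-4H-chromen-2-yl]phenyl}prop-2-yn-1-yl]oxy}phenyl benzoate | O=c1c(OCc2ccccc2)c(-c2cc(OCc3ccccc3)c(OCc3ccccc3)c(OCc3ccccc3)c2C#C[C@H](Oc2cccc(OC(=O)c3ccccc3)c2)c2ccc(OCc3ccccc3)c(OCc3ccccc3)c2)oc2cc(OCc3ccccc3)ccc12
F5 | step 11 | (2S)-2-[3,4-bis(benzyloxy)phenyl]-4-{2,3,4-tris(benzyloxy)-6-[3,7-bis(benzyloxy)-4-oxo-4H-chromen-2-yl]phenyl}-2H-chromen-7-yl benzoate | O=c1c(OCc2ccccc2)c(-c2cc(OCc3ccccc3)c(OCc3ccccc3)c(OCc3ccccc3)c2C2=C[C@@H](c3ccc(OCc4ccccc4)c(OCc4ccccc4)c3)Oc3cc(OC(=O)c4ccccc4)ccc23)oc2cc(OCc3ccccc3)ccc12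
F6 | step 8 | (E)-1-(4,4,5,5-tetramethyl-1,3,2-dioxaborolan-2-yl)-2-(PIDA-boryl)ethene | CC1(C)OB(/C=C/B2OC(=O)CN(CC(=O)O2)C2CC3CC(C2C)C3(C)C)OC1(C)C
F7 | step 12 | (2S,3S,4S)-2-[3,4-bis(benzyloxy)phenyl]-4-{2,3,4-tris(benzyloxy)-6-[3,7-bis(benzyloxy)-4-oxo-4H-chromen-2-yl]phenyl}-3-(4,4,5,5-tetramethyl-1,3,2-dioxaborolan-2-yl)-3,4-dihydro-2H-chromen-7-yl benzoate | O=c1c(OCc2ccccc2)c(-c2cc(OCc3ccccc3)c(OCc3ccccc3)c(OCc3ccccc3)c2[C@@H]2c3ccc(OC(=O)c4ccccc4)cc3O[C@H](c3ccc(OCc4ccccc4)c(OCc4ccccc4)c3)[C@H]2B2OC(C)(C)C(C)(C)O2)oc2cc(OCc3ccccc3)ccc12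
F8 | step 12 | (2R,3S,4S)-2-[3,4-bis(benzyloxy)phenyl]-4-{2,3,4-tris(benzyloxy)-6-[3,7-bis(benzyloxy)-4-oxo-4H-chromen-2-yl]phenyl}-3-hydroxy-3,4-dihydro-2H-chromen-7-yl benzoate | O=c1c(OCc2ccccc2)c(-c2cc(OCc3ccccc3)c(OCc3ccccc3)c(OCc3ccccc3)c2[C@@H]2c3ccc(OC(=O)c4ccccc4)cc3O[C@H](c3ccc(OCc4ccccc4)c(OCc4ccccc4)c3)[C@H]2O)oc2cc(OCc3ccccc3)ccc12
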